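The earlier runs and the new flask come from a simulation for an exercise.

The amounts to watch are small on one side: in the gamma run target reads 37.1% at 1.25 d, while side product reads 0%, less than the scatter of 1 percentage point.

| flask | substrate | reagent | remark | time |
|---|---|---|---|---|
| gamma | 10 mM | 3 equiv | run made earlier |  |
| eta | 15 mM | 3 equiv | run made earlier |  |
| delta | 20 mM | 4.5 equiv | run made earlier |  |
| flask | 20 mM | 3.00 equiv |  | 15 d |

| run | time / d | target / % | side product / % |
|---|---|---|---|
| gamma | 1.25 | 37.1 | 0 |
| gamma | 2.50 | 53.3 | 1.1 |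
| gamma | 5.00 | 58.1 | 1.8 |
| gamma | 10.0 | 57.0 | 1.5 |
| gamma | 20.0 | 56.8 | 0.5 |
| eta | 1.67 | 49.8 | 1.5 |
| eta | 5.00 | 59.5 | 1.7 |
| eta | 8.00 | 57.5 | 1.2 |
| eta | 12.0 | 59.0 | 3.0 |
| eta | 20.0 | 57.8 | 1.2 |
| delta | 1.67 | 65.1 | 2.7 |
| delta | 5.00 | 66.6 | 2.3 |
| delta | 8.00 | 66.8 | 1.0 |
| delta | 12.0 | 67.5 | 1.8 |
| delta | 20.0 | 67.6 | 0.6 |

(readings scatter by 1 percentage point)

- the analysis behind the earlier runs scatters by 1 percentage point, standard deviation

- ratio of target to side product at 8.0 h
- ratio of target to side product at 50 h
- ratio of target to side product at 15 d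
- which of target and side product there is more of at 15 d

The early stage of these runs is a climb of target. By 5.00 d the climb has stopped: gamma and eta, both at 3 equiv of reagent but at 10 mM and 15 mM of substrate, hold target at 58.0% of the charge on average, and delta, at 4.5 equiv, holds more, 67.6% at its last reading. In the late stage, single ratios of target to side product run from 19.7 to 114, so one reading says little.

Side product is a small correction to target, so the readings are better pooled. From 5.00 d on, the side product readings of gamma, eta and delta add up to 16.6%, a sum that carries a scatter of 3.3 points. Dividing the target readings, added likewise, by that sum gives 40.6. This is the split, the target standing per unit of side product once target has stopped climbing, a selectivity factor read from the runs.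

My own reckoning for the flask, at 3.00 equiv like gamma and eta, puts target near 58.0% and side product near 1.43% at 15 d. It puts the ratio near the split at 50 h and 15 d, and above it by an unread amount at 8.0 h. The forecast gives 40 at 8.0 h, 28 at 50 h and 48 at 15 d, with target ahead, and warns: “The ratios are therefore very uncertain, because the denominators are so small.”

The flask gives 174 at 8.0 h, 41.3 at 50 h and 37.5 at 15 d, with target ahead, 58.0% against 1.55%, beside the split of 40.6 and the reckoned 1.43%.

    substrate + reagent ⇌ intermediate B (K = 18.0 L mol⁻¹, k = 5.60 × 10⁻⁵ L mol⁻¹ s⁻¹)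
    substrate + reagent → intermediate A (k = 0.00350 L mol⁻¹ s⁻¹)
    intermediate C → intermediate D (k = 8.00 × 10⁻⁷ s⁻¹)
    reagent + intermediate A → intermediate C (k = 8.10 × 10⁻⁴ L mol⁻¹ s⁻¹)
    intermediate C → target (k = 3.00 × 10⁻⁵ s⁻¹)
    intermediate D → side product (k = 2.50 × 10⁻⁵ s⁻¹)
    2 substrate → homo dimer (k = 0.00790 L mol⁻¹ s⁻¹)

The rate constant from intermediate C to target, 3.0 × 10⁻⁵ s⁻¹, stands 37.5 to one against that from intermediate C to intermediate D, 8.0 × 10⁻⁷ s⁻¹. In the neighbour flask charged with 12.0 equiv of reagent, target stands at 82.5% at 15 d, the split makes that 2.03% of side product, and that neighbour holds 2.20%.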